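**Retrosynthetic overview**

1. The target is an olivil core (oxolane O1–C2H2–C3(OH)(CH2–ring B)–C4(CH2OH)–C5(ring A)) whose ring A phenol oxygen is bound to Cβ of a threo guaiacylglycerol chain Cα(OH)(ring C)–Cβ–CγH2OH; rings A, B and C are guaiacyl rings bought as vanillin derivatives.
2. Last C–C bond: Cα–Cβ, formed by a dibutylboron syn-aldol that joins the complete olivil core, as the (S)-4-benzyloxazolidinone imide of the ring A aryloxyacetic acid (Cγ = imide carbonyl, Cβ = enolate carbon), to O-benzylvanillin (Cα = aldehyde carbon); LiBH4 then turns Cγ into CH2OH.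
3. Enabling feature: Cβ carries the ring A ether oxygen and Cγ, so with Cγ at the acyl level it is an enolizable glycolate α-carbon, and Cα is a secondary benzylic carbinol on ring C; their syn O/O pattern is what a Z-enolate aldol delivers.
4. Olivil core: the same auxiliary steers a succinate aldol with TIPS-vanillin; lactonization closes the only ring built in the route (γ-lactone = future oxolane, C5 and C4 set). Trans-benzylation (ring B) and enolate hydroxylation anti to the C4 arm set C3, and the lactone C=O is reduced to C2H2.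
5. Protecting groups: aryl TIPS on ring A (cleaved alone before the union), TBS on the C4 CH2OH, benzyl on the ring B and ring C phenols; the C3 tertiary OH stays free.

Key step: step 15

Remark: the aryloxyacetyl imide is assumed to form the Z-boron enolate and to react with the facial sense known for alkoxyacetyl and propionyl imides of the same auxiliary. TIPS = triisopropylsilyl, TBS = tert-butyldimethylsilyl.

Step 1
Reactants: 1 vanillin
Product: 2 3-methoxy-4-(TIPS-oxy)benzaldehyde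
Conditions: TIPSCl, imidazole, DMF, rt
Reagents that add atoms: TIPSCl (triisopropylsilyl chloride), CC(C)[Si](Cl)(C(C)C)C(C)C
Why: Silyl ether formation at the phenol gives a ring A protecting group that should survive the enolate, hydride and Lewis acid steps and can later be removed by fluoride without touching benzyl ethers.

Step 2
Reactants: 3 (S)-4-benzyloxazolidin-2-one; 4 methyl 4-chloro-4-oxobutanoate
Product: 6 methyl 4-[(S)-4-benzyl-2-oxooxazolidin-3-yl]-4-oxobutanoate, via N-lithio oxazolidinone 5 (not isolated)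
Conditions: n-BuLi, THF, −78 °C; then 4, −78 → 0 °C
Reagents that add atoms: none
Why: N-acylation of the lithiated oxazolidinone by the acid chloride is the standard imide synthesis and leaves the methyl ester untouched at low temperature.

Step 3
Reactants: 6 methyl 4-[(S)-4-benzyl-2-oxooxazolidin-3-yl]-4-oxobutanoate; 2 3-methoxy-4-(TIPS-oxy)benzaldehyde
Product: 10 (S)-4-benzyl-3-{(2S,3S)-2-[3-methoxy-4-(TIPS-oxy)phenyl]-5-oxotetrahydrofuran-3-carbonyl}oxazolidin-2-one, via Z-dibutylboron enolate 7 (not isolated), via boron aldolate 8 (not isolated), via hydroxy ester 9 (not isolated)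
Conditions: Bu2BOTf, iPr2NEt, CH2Cl2, −78 → 0 °C; 2, −78 → 0 °C; MeOH, pH 7 buffer, 30% H2O2, 0 °C; then PPTS (cat.), CH2Cl2, rt
Reagents that add atoms: none
Why: Evans syn-aldol followed by lactonization: the Z-boron enolate, formed only at the imide CH2, should add to the aldehyde through a closed chair transition state on the face away from the auxiliary benzyl group, setting C5 (S) and C4 of the future oxolane, and the syn γ-hydroxy ester then closes to the trans-disubstituted γ-lactone.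

Step 4
Reactants: 10 the lactone imide
Product: 11 (2S,3S)-2-[3-methoxy-4-(TIPS-oxy)phenyl]-5-oxotetrahydrofuran-3-carboxylic acid
Conditions: LiOH, 30% H2O2, THF/H2O, 0 °C; aq. Na2SO3; dilute HCl to pH 2–3
Reagents that add atoms: hydrogen peroxide (as LiOOH), OO
Why: Lithium hydroperoxide hydrolysis attacks the exocyclic imide carbonyl selectively and should release the acid and the auxiliary without epimerization, any opened lactone reclosing on acidification.

Step 5
Reactants: 11 the lactone acid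
Product: 12 (4R,5S)-4-(hydroxymethyl)-5-[3-methoxy-4-(TIPS-oxy)phenyl]dihydrofuran-2(3H)-one
Conditions: BH3·SMe2, THF, 0 °C → rt; MeOH quench
Reagents that add atoms: none
Why: Borane reduction is chemoselective for a carboxylic acid over a lactone, so the C4 carbon substituent should reach the alcohol level with the ring intact.

Step 6
Reactants: 12 the hydroxymethyl lactone
Product: 13 (4R,5S)-4-(TBS-oxymethyl)-5-[3-methoxy-4-(TIPS-oxy)phenyl]dihydrofuran-2(3H)-one
Conditions: TBSCl, imidazole, DMF, 0 °C → rt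
Reagents that add atoms: TBSCl (tert-butyldimethylsilyl chloride), CC(C)(C)[Si](C)(C)Cl
Why: Silyl ether formation at the primary alcohol under weakly basic conditions should outpace translactonization and masks the hydroxyl for the enolate steps.

Step 7
Reactants: 14 [4-(benzyloxy)-3-methoxyphenyl]methanol
Product: 15 1-(benzyloxy)-4-(bromomethyl)-2-methoxybenzene
Conditions: PBr3, Et2O, 0 °C
Reagents that add atoms: PBr3 (phosphorus tribromide), BrP(Br)Br
Why: Nucleophilic substitution of the activated benzylic alcohol by bromide gives the ring B alkylating agent, which is used without storage.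

Step 8
Reactants: 13 the TBS lactone; 15 1-(benzyloxy)-4-(bromomethyl)-2-methoxybenzene
Product: 17 (3S,4R,5S)-3-[4-(benzyloxy)-3-methoxybenzyl]-4-(TBS-oxymethyl)-5-[3-methoxy-4-(TIPS-oxy)phenyl]dihydrofuran-2(3H)-one, via lithium enolate 16 (not isolated)
Conditions: LiHMDS, THF, −78 °C; 15, DMPU, −78 → −30 °C
Reagents that add atoms: none
Why: Lactone enolate alkylation should place the benzyl group anti to the C4 arm (3,4-trans), although this centre is made planar again in the next step and its configuration is not needed.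

Step 9
Reactants: 17 the α-benzyl lactone
Product: 19 (3S,4R,5S)-3-[4-(benzyloxy)-3-methoxybenzyl]-3-hydroxy-4-(TBS-oxymethyl)-5-[3-methoxy-4-(TIPS-oxy)phenyl]dihydrofuran-2(3H)-one, via potassium enolate 18 (not isolated)
Conditions: KHMDS, THF, −78 °C; 2-(phenylsulfonyl)-3-phenyloxaziridine, −78 °C; aq. NH4Cl
Reagents that add atoms: 2-(phenylsulfonyl)-3-phenyloxaziridine, O=S(=O)(c1ccccc1)N1OC1c1ccccc1
Why: Electrophilic α-hydroxylation of a lactone enolate by an N-sulfonyloxaziridine should deliver oxygen to the face opposite the adjacent C4 silyloxymethyl group, which puts OH trans and the ring B benzyl cis to that group, i.e. the 3S tertiary carbinol of the target.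

Step 10
Reactants: 19 the α-hydroxy lactone
Product: 20 (3S,4R,5S)-3-[4-(benzyloxy)-3-methoxybenzyl]-4-(TBS-oxymethyl)-5-[3-methoxy-4-(TIPS-oxy)phenyl]tetrahydrofuran-2,3-diol (lactol as both anomers)
Conditions: DIBAL-H, CH2Cl2, −78 °C; aq. potassium sodium tartrate
Reagents that add atoms: none
Why: Partial reduction of a lactone by DIBAL-H should stop at the lactol because the tetrahedral aluminium alkoxide is stable at −78 °C, one extra hydride equivalent being consumed by the tertiary hydroxyl.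

Step 11
Reactants: 20 the lactol
Product: 21 (3S,4R,5S)-3-[4-(benzyloxy)-3-methoxybenzyl]-4-(TBS-oxymethyl)-5-[3-methoxy-4-(TIPS-oxy)phenyl]tetrahydrofuran-3-ol
Conditions: Et3SiH, BF3·OEt2, CH2Cl2, −78 → −40 °C; aq. NaHCO3
Reagents that add atoms: none
Why: Ionic hydrogenation of the lactol: BF3 ionizes the anomeric hydroxyl to the cyclic oxocarbenium ion, which Et3SiH should reduce to the C2 methylene of the oxolane without touching a stereocentre.

Step 12
Reactants: 21 the fully protected oxolane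
Product: 22 (3S,4R,5S)-3-[4-(benzyloxy)-3-methoxybenzyl]-4-(TBS-oxymethyl)-5-(4-hydroxy-3-methoxyphenyl)tetrahydrofuran-3-ol
Conditions: TBAF, AcOH, THF, 0 °C
Reagents that add atoms: none
Why: Fluoride desilylation is much faster for an aryl silyl ether (phenoxide leaving group) than for a primary alkyl TBS ether, so buffered fluoride at 0 °C should free only the ring A phenol.

Step 13
Reactants: 3 (S)-4-benzyloxazolidin-2-one; 23 bromoacetyl bromide
Product: 25 (S)-4-benzyl-3-(bromoacetyl)oxazolidin-2-one, via N-sodio oxazolidinone 24 (not isolated)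
Conditions: NaH, THF, 0 °C; then added to 23, THF, −78 → 0 °C
Reagents that add atoms: none
Why: Deprotonation by NaH gives the sodium salt of the oxazolidinone, which is N-acylated at the acyl bromide; inverse addition at low temperature should keep the alkyl bromide from being displaced.

Step 14
Reactants: 22 the ring A phenol; 25 (S)-4-benzyl-3-(bromoacetyl)oxazolidin-2-one
Product: 26 (S)-4-benzyl-3-[(4-{(2S,3R,4S)-4-[4-(benzyloxy)-3-methoxybenzyl]-4-hydroxy-3-(TBS-oxymethyl)tetrahydrofuran-2-yl}-2-methoxyphenoxy)acetyl]oxazolidin-2-one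
Conditions: K2CO3, acetone, rt
Reagents that add atoms: none
Why: Williamson ether synthesis: the phenoxide should displace the activated α-bromo imide bromide, whereas the tertiary alcohol is not deprotonated by carbonate.

Step 15
Reactants: 26 the aryloxyacetyl imide; 27 4-(benzyloxy)-3-methoxybenzaldehyde
Product: 30 (S)-4-benzyl-3-[(2S,3R)-3-[4-(benzyloxy)-3-methoxyphenyl]-3-hydroxy-2-(4-{(2S,3R,4S)-4-[4-(benzyloxy)-3-methoxybenzyl]-4-hydroxy-3-(TBS-oxymethyl)tetrahydrofuran-2-yl}-2-methoxyphenoxy)propanoyl]oxazolidin-2-one, via bis-borylated Z-enolate 28 (not isolated), via bis-boron aldolate 29 (not isolated)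
Conditions: Bu2BOTf (2.3 equiv), iPr2NEt (2.8 equiv), CH2Cl2, −78 → 0 °C; 27, −78 → 0 °C; MeOH, pH 7 buffer, 30% H2O2, 0 °C
Reagents that add atoms: none
Why: Bu2BOTf and iPr2NEt should first cap the free C3 hydroxyl as its dibutylborinate and then convert the imide into the chelated Z-boron enolate 28, which adds to aldehyde 27 through a closed chair six-membered transition state to give aldolate 29, freed by the oxidative work-up. The closest known reaction type is the Evans dibutylboron syn-aldol of N-(alkoxyacetyl)- and N-(aryloxyacetyl)oxazolidinones with aromatic aldehydes. No ring is closed; the only cyclic event is the boron-bridged transition state. Cβ (2S in 30) and Cα (3R in 30) are both new: their syn relation follows from the Z-enolate geometry, and their absolute sense from the benzyl group of the (S)-auxiliary, which shields one enolate face in the dipole-minimized conformer. The step needs site selectivity (the imide CH2 is the only enolizable position and the one free hydroxyl is masked in the flask), facial selectivity (auxiliary control, remote from the oxolane stereocentres) and survival of the acid-labile benzylic C5–O bond, which the amine-buffered medium and low temperature should secure.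

Step 16
Reactants: 30 the aldol adduct
Product: 31 (1R,2R)-1-[4-(benzyloxy)-3-methoxyphenyl]-2-(4-{(2S,3R,4S)-4-[4-(benzyloxy)-3-methoxybenzyl]-4-hydroxy-3-(TBS-oxymethyl)tetrahydrofuran-2-yl}-2-methoxyphenoxy)propane-1,3-diol
Conditions: LiBH4, MeOH (1 equiv), THF, 0 °C
Reagents that add atoms: none
Why: Reductive cleavage of the N-acyl oxazolidinone by LiBH4 should give the Cγ primary alcohol directly and free the auxiliary, the descriptor at Cβ changing from S to R only because the priority of Cγ drops.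

Step 17
Reactants: 31 the TBS-protected diol
Product: 32 (1R,2R)-1-[4-(benzyloxy)-3-methoxyphenyl]-2-(4-{(2S,3R,4S)-4-[4-(benzyloxy)-3-methoxybenzyl]-4-hydroxy-3-(hydroxymethyl)tetrahydrofuran-2-yl}-2-methoxyphenoxy)propane-1,3-diol
Conditions: TBAF, THF, 0 °C → rt
Reagents that add atoms: none
Why: Fluoride desilylation of the primary TBS ether is done before debenzylation, while the substrate is still a neutral and easily purified dibenzyl ether.

Step 18
Reactants: 32 the dibenzyl ether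
Product: 33 (1R,2R)-1-(4-hydroxy-3-methoxyphenyl)-2-{4-[(2S,3R,4S)-4-hydroxy-4-(4-hydroxy-3-methoxybenzyl)-3-(hydroxymethyl)tetrahydrofuran-2-yl]-2-methoxyphenoxy}propane-1,3-diol (target)
Conditions: H2 (1 atm), 10% Pd/C, EtOAc/EtOH, rt
Reagents that add atoms: none
Why: Catalytic hydrogenolysis of the two aryl benzyl ethers under neutral conditions, stopped at full conversion, should leave the benzylic C–O bonds at Cα and C5 intact.

**Compound list**

1 | vanillin | COc1cc(C=O)ccc1O | starting material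
2 | 3-methoxy-4-(TIPS-oxy)benzaldehyde | COc1cc(C=O)ccc1O[Si](C(C)C)(C(C)C)C(C)C | intermediate
3 | (S)-4-benzyloxazolidin-2-one | O=C1N[C@@H](Cc2ccccc2)CO1 | starting material
4 | methyl 4-chloro-4-oxobutanoate | COC(=O)CCC(Cl)=O | starting material
5 | N-lithio-(S)-4-benzyloxazolidin-2-one | [Li]N1C(=O)OC[C@@H]1Cc1ccccc1 | intermediate (not isolated)
6 | methyl 4-[(S)-4-benzyl-2-oxooxazolidin-3-yl]-4-oxobutanoate | COC(=O)CCC(=O)N1C(=O)OC[C@@H]1Cc1ccccc1 | intermediate
7 | Z-dibutylboron enolate of 6 | CCCCB(CCCC)O/C(=C\CC(=O)OC)N1C(=O)OC[C@@H]1Cc1ccccc1 | intermediate (not isolated)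
8 | dibutylboron aldolate of 9 | CCCCB(CCCC)O[C@H](c1ccc(O[Si](C(C)C)(C(C)C)C(C)C)c(OC)c1)[C@H](CC(=O)OC)C(=O)N1C(=O)OC[C@@H]1Cc1ccccc1 | intermediate (not isolated)
9 | methyl (3S,4S)-3-[(S)-4-benzyl-2-oxooxazolidine-3-carbonyl]-4-hydroxy-4-[3-methoxy-4-(TIPS-oxy)phenyl]butanoate | O[C@H](c1ccc(O[Si](C(C)C)(C(C)C)C(C)C)c(OC)c1)[C@H](CC(=O)OC)C(=O)N1C(=O)OC[C@@H]1Cc1ccccc1 | intermediate (not isolated)
10 | (S)-4-benzyl-3-{(2S,3S)-2-[3-methoxy-4-(TIPS-oxy)phenyl]-5-oxotetrahydrofuran-3-carbonyl}oxazolidin-2-one | C1C(=O)O[C@H](c2ccc(O[Si](C(C)C)(C(C)C)C(C)C)c(OC)c2)[C@H]1C(=O)N1C(=O)OC[C@@H]1Cc1ccccc1 | intermediate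
11 | (2S,3S)-2-[3-methoxy-4-(TIPS-oxy)phenyl]-5-oxotetrahydrofuran-3-carboxylic acid | C1C(=O)O[C@H](c2ccc(O[Si](C(C)C)(C(C)C)C(C)C)c(OC)c2)[C@H]1C(=O)O | intermediate
12 | (4R,5S)-4-(hydroxymethyl)-5-[3-methoxy-4-(TIPS-oxy)phenyl]dihydrofuran-2(3H)-one | C1C(=O)O[C@H](c2ccc(O[Si](C(C)C)(C(C)C)C(C)C)c(OC)c2)[C@H]1CO | intermediate
13 | (4R,5S)-4-(TBS-oxymethyl)-5-[3-methoxy-4-(TIPS-oxy)phenyl]dihydrofuran-2(3H)-one | C1C(=O)O[C@H](c2ccc(O[Si](C(C)C)(C(C)C)C(C)C)c(OC)c2)[C@H]1CO[Si](C)(C)C(C)(C)C | intermediate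
14 | [4-(benzyloxy)-3-methoxyphenyl]methanol | COc1cc(CO)ccc1OCc1ccccc1 | starting material
15 | 1-(benzyloxy)-4-(bromomethyl)-2-methoxybenzene | COc1cc(CBr)ccc1OCc1ccccc1 | intermediate
16 | lithium enolate of 13 | C1=C(O[Li])O[C@H](c2ccc(O[Si](C(C)C)(C(C)C)C(C)C)c(OC)c2)[C@H]1CO[Si](C)(C)C(C)(C)C | intermediate (not isolated)
17 | (3S,4R,5S)-3-[4-(benzyloxy)-3-methoxybenzyl]-4-(TBS-oxymethyl)-5-[3-methoxy-4-(TIPS-oxy)phenyl]dihydrofuran-2(3H)-one | COc1cc(C[C@@H]2C(=O)O[C@H](c3ccc(O[Si](C(C)C)(C(C)C)C(C)C)c(OC)c3)[C@H]2CO[Si](C)(C)C(C)(C)C)ccc1OCc1ccccc1 | intermediate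
18 | potassium enolate of 17 | COc1cc(CC2=C(O[K])O[C@H](c3ccc(O[Si](C(C)C)(C(C)C)C(C)C)c(OC)c3)[C@H]2CO[Si](C)(C)C(C)(C)C)ccc1OCc1ccccc1 | intermediate (not isolated)
19 | (3S,4R,5S)-3-[4-(benzyloxy)-3-methoxybenzyl]-3-hydroxy-4-(TBS-oxymethyl)-5-[3-methoxy-4-(TIPS-oxy)phenyl]dihydrofuran-2(3H)-one | COc1cc(C[C@@]2(O)C(=O)O[C@H](c3ccc(O[Si](C(C)C)(C(C)C)C(C)C)c(OC)c3)[C@H]2CO[Si](C)(C)C(C)(C)C)ccc1OCc1ccccc1 | intermediate
20 | (3S,4R,5S)-3-[4-(benzyloxy)-3-methoxybenzyl]-4-(TBS-oxymethyl)-5-[3-methoxy-4-(TIPS-oxy)phenyl]tetrahydrofuran-2,3-diol, both anomers | COc1cc(C[C@@]2(O)C(O)O[C@H](c3ccc(O[Si](C(C)C)(C(C)C)C(C)C)c(OC)c3)[C@H]2CO[Si](C)(C)C(C)(C)C)ccc1OCc1ccccc1 | intermediate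
21 | (3S,4R,5S)-3-[4-(benzyloxy)-3-methoxybenzyl]-4-(TBS-oxymethyl)-5-[3-methoxy-4-(TIPS-oxy)phenyl]tetrahydrofuran-3-ol | COc1cc(C[C@@]2(O)CO[C@H](c3ccc(O[Si](C(C)C)(C(C)C)C(C)C)c(OC)c3)[C@H]2CO[Si](C)(C)C(C)(C)C)ccc1OCc1ccccc1 | intermediate
22 | (3S,4R,5S)-3-[4-(benzyloxy)-3-methoxybenzyl]-4-(TBS-oxymethyl)-5-(4-hydroxy-3-methoxyphenyl)tetrahydrofuran-3-ol | COc1cc(C[C@@]2(O)CO[C@H](c3ccc(O)c(OC)c3)[C@H]2CO[Si](C)(C)C(C)(C)C)ccc1OCc1ccccc1 | intermediate
23 | bromoacetyl bromide | BrCC(Br)=O | starting material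
24 | N-sodio-(S)-4-benzyloxazolidin-2-one | [Na]N1C(=O)OC[C@@H]1Cc1ccccc1 | intermediate (not isolated)
25 | (S)-4-benzyl-3-(bromoacetyl)oxazolidin-2-one | BrCC(=O)N1C(=O)OC[C@@H]1Cc1ccccc1 | intermediate
26 | (S)-4-benzyl-3-[(4-{(2S,3R,4S)-4-[4-(benzyloxy)-3-methoxybenzyl]-4-hydroxy-3-(TBS-oxymethyl)tetrahydrofuran-2-yl}-2-methoxyphenoxy)acetyl]oxazolidin-2-one | COc1cc(C[C@@]2(O)CO[C@H](c3ccc(OCC(=O)N4C(=O)OC[C@@H]4Cc4ccccc4)c(OC)c3)[C@H]2CO[Si](C)(C)C(C)(C)C)ccc1OCc1ccccc1 | intermediate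
27 | 4-(benzyloxy)-3-methoxybenzaldehyde | COc1cc(C=O)ccc1OCc1ccccc1 | starting material
28 | Z-dibutylboron enolate of 26 bearing a dibutylborinate on the C3 oxygen | COc1cc(C[C@@]2(OB(CCCC)CCCC)CO[C@H](c3ccc(O/C=C(\OB(CCCC)CCCC)N4C(=O)OC[C@@H]4Cc4ccccc4)c(OC)c3)[C@H]2CO[Si](C)(C)C(C)(C)C)ccc1OCc1ccccc1 | intermediate (not isolated)
29 | bis(dibutylboron) derivative of 30 (aldolate oxygen and C3 oxygen) | COc1cc(C[C@@]2(OB(CCCC)CCCC)CO[C@H](c3ccc(O[C@H](C(=O)N4C(=O)OC[C@@H]4Cc4ccccc4)[C@H](OB(CCCC)CCCC)c4ccc(OCc5ccccc5)c(OC)c4)c(OC)c3)[C@H]2CO[Si](C)(C)C(C)(C)C)ccc1OCc1ccccc1 | intermediate (not isolated)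
30 | (S)-4-benzyl-3-[(2S,3R)-3-[4-(benzyloxy)-3-methoxyphenyl]-3-hydroxy-2-(aryloxy)propanoyl]oxazolidin-2-one, aryloxy as in 26 | COc1cc(C[C@@]2(O)CO[C@H](c3ccc(O[C@H](C(=O)N4C(=O)OC[C@@H]4Cc4ccccc4)[C@H](O)c4ccc(OCc5ccccc5)c(OC)c4)c(OC)c3)[C@H]2CO[Si](C)(C)C(C)(C)C)ccc1OCc1ccccc1 | intermediate
31 | (1R,2R)-1-[4-(benzyloxy)-3-methoxyphenyl]-2-(aryloxy)propane-1,3-diol, aryloxy as in 26 | COc1cc(C[C@@]2(O)CO[C@H](c3ccc(O[C@H](CO)[C@H](O)c4ccc(OCc5ccccc5)c(OC)c4)c(OC)c3)[C@H]2CO[Si](C)(C)C(C)(C)C)ccc1OCc1ccccc1 | intermediate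
32 | 31 bearing a free oxolane CH2OH (dibenzyl ether of the target) | COc1cc(C[C@@]2(O)CO[C@H](c3ccc(O[C@H](CO)[C@H](O)c4ccc(OCc5ccccc5)c(OC)c4)c(OC)c3)[C@H]2CO)ccc1OCc1ccccc1 | intermediate
33 | (1R,2R)-1-(4-hydroxy-3-methoxyphenyl)-2-{4-[(2S,3R,4S)-4-hydroxy-4-(4-hydroxy-3-methoxybenzyl)-3-(hydroxymethyl)tetrahydrofuran-2-yl]-2-methoxyphenoxy}propane-1,3-diol | COc1cc(C[C@@]2(O)CO[C@H](c3ccc(O[C@H](CO)[C@H](O)c4ccc(O)c(OC)c4)c(OC)c3)[C@H]2CO)ccc1O | target

Total steps: 18. Longest linear sequence: 15 (steps 1, 3–6, 8–12, 14–18).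

**Steps most likely to fail**

Risk 1, step 15: boron may be diverted by the free tertiary hydroxyl and the many ether oxygens, leading to incomplete enolization or eroded facial selectivity, and the Lewis acid may ionize the benzylic C5–O bond. The fallback sets out from 22 and comes back at 31; it makes the Cα–Cβ bond without a Lewis acid and sets both stereocentres afterwards by catalyst control. O-Alkylation of 22 with ethyl bromoacetate (K2CO3, acetone) should give the ethyl aryloxyacetate F1. Its lithium enolate (LDA, 2.2 equiv, THF, −78 °C) adds to aldehyde 27 to give the β-hydroxy ester stereoisomer mixture F2. IBX in DMSO oxidizes the benzylic carbinol to the configurationally labile β-keto ester F3. Transfer hydrogenation under dynamic kinetic resolution (RuCl(p-cymene)[(S,S)-TsDPEN], HCO2H/Et3N, rt), a known syn-selective reduction of α-alkoxy β-keto esters, should give the syn-(2S,3R) β-hydroxy ester F4. LiBH4 then reduces the ester to 31.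

Risk 2, step 9: oxygen transfer to the hindered tetrasubstituted enolate may show poor facial selectivity, or the tertiary alkoxide may be captured by the sulfonimine by-product. The fallback sets out from 13 and comes back at 19; the tertiary carbinol is built as a spiro-epoxide on a less hindered exocyclic alkene and ring B is attached last. Aminomethylation of 13 (LiHMDS; N,N-dimethylmethyleneiminium iodide) gives the Mannich base F5, MeI gives the trimethylammonium iodide F6, and aq. NaHCO3 eliminates it to the α-methylene lactone F7. Nucleophilic epoxidation (tBuOOH, DBU, CH2Cl2) should close the epoxide anti to the C4 arm and give the spiro-epoxy lactone F8. The arylmagnesium bromide F9 (from commercial 1-(benzyloxy)-4-bromo-2-methoxybenzene and Mg, THF) in the presence of catalytic CuI at −40 °C opens the epoxide at its CH2 carbon to give 19.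

Risk 3, step 11: BF3 may ionize the benzylic C5–O bond or trigger a 1,2-shift in the α-hydroxy oxocarbenium ion. The fallback sets out from 19 and comes back at 21; the ring is opened and reclosed by O-alkylation under acid-free conditions. LiBH4 (THF, 0 °C → rt) reduces the lactone to the triol F10. TsCl in pyridine, catalysed by DMAP (0 → 60 °C), sulfonylates the primary hydroxyl to the primary tosylate F11, which the secondary benzylic hydroxyl displaces in a 5-exo-tet Williamson closure to give 21, leaving C5 untouched; pyridine is too weak a base to ionize the tertiary hydroxyl, which should keep epoxide closure slow.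

Further compounds
F1 | step 15 | ethyl (4-{(2S,3R,4S)-4-[4-(benzyloxy)-3-methoxybenzyl]-4-hydroxy-3-(TBS-oxymethyl)tetrahydrofuran-2-yl}-2-methoxyphenoxy)acetate | COc1cc(C[C@@]2(O)CO[C@H](c3ccc(OCC(=O)OCC)c(OC)c3)[C@H]2CO[Si](C)(C)C(C)(C)C)ccc1OCc1ccccc1
F2 | step 15 | ethyl 3-[4-(benzyloxy)-3-methoxyphenyl]-3-hydroxy-2-(aryloxy)propanoate, stereoisomer mixture at C2 and C3, aryloxy as in F1 | COc1cc(C[C@@]2(O)CO[C@H](c3ccc(OC(C(=O)OCC)C(O)c4ccc(OCc5ccccc5)c(OC)c4)c(OC)c3)[C@H]2CO[Si](C)(C)C(C)(C)C)ccc1OCc1ccccc1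
F3 | step 15 | ethyl 3-[4-(benzyloxy)-3-methoxyphenyl]-3-oxo-2-(aryloxy)propanoate, C2 epimers, aryloxy as in F1 | COc1cc(C[C@@]2(O)CO[C@H](c3ccc(OC(C(=O)OCC)C(=O)c4ccc(OCc5ccccc5)c(OC)c4)c(OC)c3)[C@H]2CO[Si](C)(C)C(C)(C)C)ccc1OCc1ccccc1
F4 | step 15 | ethyl (2S,3R)-3-[4-(benzyloxy)-3-methoxyphenyl]-3-hydroxy-2-(aryloxy)propanoate, aryloxy as in F1 | COc1cc(C[C@@]2(O)CO[C@H](c3ccc(O[C@H](C(=O)OCC)[C@H](O)c4ccc(OCc5ccccc5)c(OC)c4)c(OC)c3)[C@H]2CO[Si](C)(C)C(C)(C)C)ccc1OCc1ccccc1
F5 | step 9 | 3,4-trans-3-[(dimethylamino)methyl] derivative of lactone 13 | CN(C)C[C@@H]1C(=O)O[C@H](c2ccc(O[Si](C(C)C)(C(C)C)C(C)C)c(OC)c2)[C@H]1CO[Si](C)(C)C(C)(C)C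
F6 | step 9 | trimethylammonium iodide of F5 | C[N+](C)(C)C[C@@H]1C(=O)O[C@H](c2ccc(O[Si](C(C)C)(C(C)C)C(C)C)c(OC)c2)[C@H]1CO[Si](C)(C)C(C)(C)C.[I-]
F7 | step 9 | (4R,5S)-3-methylene-4-(TBS-oxymethyl)-5-[3-methoxy-4-(TIPS-oxy)phenyl]dihydrofuran-2(3H)-one | C=C1C(=O)O[C@H](c2ccc(O[Si](C(C)C)(C(C)C)C(C)C)c(OC)c2)[C@H]1CO[Si](C)(C)C(C)(C)C
F8 | step 9 | spiro-epoxide of F7, epoxide oxygen anti to the TBS-oxymethyl group | C1O[C@@]12C(=O)O[C@H](c3ccc(O[Si](C(C)C)(C(C)C)C(C)C)c(OC)c3)[C@H]2CO[Si](C)(C)C(C)(C)C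
F9 | step 9 | [4-(benzyloxy)-3-methoxyphenyl]magnesium bromide | COc1cc([Mg]Br)ccc1OCc1ccccc1
F10 | step 11 | (2S,3R)-2-[4-(benzyloxy)-3-methoxybenzyl]-3-{(S)-hydroxy[3-methoxy-4-(TIPS-oxy)phenyl]methyl}-4-(TBS-oxy)butane-1,2-diol | COc1cc(C[C@@](O)(CO)[C@H](CO[Si](C)(C)C(C)(C)C)[C@H](O)c2ccc(O[Si](C(C)C)(C(C)C)C(C)C)c(OC)c2)ccc1OCc1ccccc1
F11 | step 11 | primary p-toluenesulfonate of F10 | COc1cc(C[C@@](O)(COS(=O)(=O)c2ccc(C)cc2)[C@H](CO[Si](C)(C)C(C)(C)C)[C@H](O)c2ccc(O[Si](C(C)C)(C(C)C)C(C)C)c(OC)c2)ccc1OCc1ccccc1
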